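## Retrosynthetic overview
1. γ-Lactone (last ring): the C16 allylic CH2OH arm is oxidised to the acid level and closes onto 2-OH. This parallels oxidation of the isopropenyl arm of a cembrene.
2. 14-Membered ring: the C1–C2 bond is made by an aluminium-templated carbonyl-ene macrocyclisation of an open, fully oxygenated geranylgeranyl-type epoxy aldehyde. The C1=C15 π bond attacks C2 and H leaves from C17, which is the bond, polarity and termination of the cyclase. This step sets C1 and C2.
3. Oxirane (first ring): Sharpless epoxidation of the C2 allylic alcohol on the open chain gives 3S,4S.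
4. Chain: C5 units are joined head to tail. Two catalyst-controlled vinylogous Mukaiyama aldol reactions form C5–C6 and C9–C10 (5R, 9S). C14 comes from methylenation/hydroboration, and C14–C1 from an asymmetric Ni/Cr coupling (14R).
5. Ring order: oxirane → carbocycle → lactone.

**Numbering:** cembrane numbering of the target is used for all compounds.
- C1 is the ring CH bearing the acrylate; C2 is the lactone O–CH.
- C3/C4 carry the epoxide, C5 the OAc, C9 the OH and C14 the OAc.
- The ring alkenes are C7=C8 and C11=C12.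
- C15 is the acrylate α-carbon, C16 the C=O and C17 the =CH2.
- C18, C19 and C20 are the methyls on C4, C8 and C12.
- Target: 1R,2S,3S,4S,5R,9S,14R,7E,11E.

**Assumption:** the facial sense of the enantiomeric catalysts and ligand in steps 2, 4 and 11 is taken from the accepted models for simple aldehydes. Both antipodes are available, so a reversed sense only swaps the antipode.

## Route

Step 1
Reactants: 1 tiglic aldehyde
Product: 2 (1E)-1-(tert-butyldimethylsilyloxy)-2-methylbuta-1,3-diene
Conditions: TBSOTf, Et3N, Et2O, 0 °C → rt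
Reagents that add atoms: tert-butyldimethylsilyl triflate, CC(C)(C)[Si](C)(C)OS(=O)(=O)C(F)(F)F
Why: Soft γ-enolisation (silyl dienol ether formation), in which O-silylation of the enal is followed by removal of a γ-proton by Et3N; no stereocentre is formed.

Step 2
Reactants: 3 (E)-4-acetoxy-2-methylbut-2-enal; 2 silyl dienol ether
Product: 4 (2E,5R,6E)-8-acetoxy-5-hydroxy-2,6-dimethylocta-2,6-dienal
Conditions: B-phenyl oxazaborolidinone from N-Ts-L-tryptophan (50 mol%), i-PrOH (1.1 equiv), EtCN, −78 °C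
Reagents that add atoms: none
Why: Asymmetric vinylogous Mukaiyama aldol reaction, in which the boron-bound α-methyl enal is attacked at one face by the γ-carbon of 2; this sets 5R and delivers the E-enal at the right oxidation level for the next cycle.

Step 3
Reactants: 4 hydroxy enal
Product: 5 (2E,5R,6E)-5,8-diacetoxy-2,6-dimethylocta-2,6-dienal
Conditions: Ac2O, pyridine, DMAP (cat.), CH2Cl2, 0 °C
Reagents that add atoms: acetic anhydride, CC(=O)OC(C)=O
Why: DMAP-catalysed acylation installs the final C5 acetate without touching C5 or the enal.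

Step 4
Reactants: 5 diacetoxy enal; 2 silyl dienol ether
Product: 6 (2E,5S,6E,9R,10E)-9,12-diacetoxy-5-hydroxy-2,6,10-trimethyldodeca-2,6,10-trienal (cembrane 5R,9S)
Conditions: B-phenyl oxazaborolidinone from N-Ts-D-tryptophan (50 mol%), i-PrOH (1.1 equiv), EtCN, −78 °C
Reagents that add atoms: none
Why: Second asymmetric vinylogous Mukaiyama aldol reaction, where the enantiomeric catalyst sets 9S under catalyst control (C5 is 1,5-remote) and builds the E C11=C12 alkene.

Step 5
Reactants: 6 hydroxy trienal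
Product: 7 9-O-TBS ether of 6
Conditions: TBSCl, imidazole, DMF, rt
Reagents that add atoms: tert-butyldimethylsilyl chloride, CC(C)(C)[Si](C)(C)Cl
Why: Standard silylation, so that the only hydroxyl that stays free in the target receives the only group removed at the end.

Step 6
Reactants: 7 silyloxy trienal
Product: 8 (2E,4R,6E,8S,10E)-8-(tert-butyldimethylsilyloxy)-3,7,11-trimethyltrideca-2,6,10,12-tetraene-1,4-diyl diacetate
Conditions: Ph3PCH3Br, KHMDS, THF, −78 → 0 °C (1.1 equiv ylide)
Reagents that add atoms: methyltriphenylphosphonium bromide, C[P+](c1ccccc1)(c1ccccc1)c1ccccc1.[Br-]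
Why: Wittig methylenation adds C14; the non-enolisable α-methyl enal reacts far faster than the acetates at low temperature.

Step 7
Reactants: 8 terminal diene
Product: 10 C14 primary alcohol (13-hydroxy-trideca-2,6,10-triene analogue of 8), via B-alkyl-9-BBN adduct 9 (not isolated)
Conditions: 9-BBN, THF, 0 °C → rt; then NaBO3·4H2O, THF–H2O, rt
Reagents that add atoms: sodium perborate, [Na+].[Na+].O[B-]1(O)OO[B-](O)(O)OO1
Why: Chemoselective anti-Markovnikov hydroboration–oxidation, in which 9-BBN adds only to the monosubstituted diene terminus, the trisubstituted alkenes are inert and perborate spares the acetates.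

Step 8
Reactants: 10 homoallylic alcohol
Product: 11 C14 aldehyde (β,γ-unsaturated; used crude)
Conditions: Dess–Martin periodinane, pyridine, CH2Cl2, 0 °C
Reagents that add atoms: none
Why: Buffered Dess–Martin oxidation is neutral and fast, so the C11=C12 alkene does not move into conjugation.

Step 9
Reactants: 12 propargyl alcohol
Product: 14 (E)-3-iodo-2-methylprop-2-en-1-ol, via alkenylalane 13 (not isolated)
Conditions: AlMe3 (3 equiv), Cp2ZrCl2 (25 mol%), CH2Cl2, 0 °C → rt; then I2, THF, −30 °C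
Reagents that add atoms: trimethylaluminium, C[Al](C)C; iodine, II
Why: Negishi Zr-catalysed syn-carboalumination followed by iodinolysis with retention places C17 (Me) cis and C16 (CH2OH) trans to iodine.

Step 10
Reactants: 14 iodo alcohol
Product: 15 (E)-tert-butyl[(3-iodo-2-methylprop-2-enyl)oxy]dimethylsilane
Conditions: TBSCl, imidazole, CH2Cl2, rt
Reagents that add atoms: tert-butyldimethylsilyl chloride, CC(C)(C)[Si](C)(C)Cl
Why: Standard silylation; C16 is carried at the alcohol level and is unmasked together with 9-OH.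

Step 11
Reactants: 11 C14 aldehyde; 15 alkenyl iodide
Product: 17 (2E,4R,6E,8S,10E,13R,14E)-8,16-bis(tert-butyldimethylsilyloxy)-13-hydroxy-3,7,11,15-tetramethylhexadeca-2,6,10,14-tetraene-1,4-diyl diacetate (cembrane 5R,9S,14R), via alkenylchromium(III) species 16 (not isolated)
Conditions: CrCl2 (4 equiv), NiCl2 (1 mol%), chiral oxazoline–sulfonamide ligand, Et3N, THF, rt
Reagents that add atoms: none
Why: Asymmetric Nozaki–Hiyama–Kishi coupling, whose neutral conditions tolerate the acetates and the isomerisable aldehyde, retain the alkene geometry and let the ligand-bound Cr(III) select the aldehyde face to give 14R.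

Step 12
Reactants: 17 diacetate
Product: 18 C2 allylic alcohol (2,14-diol; 5-OAc kept; 5R,9S,14R)
Conditions: Mg(OMe)2 (0.5 equiv), MeOH, 0 °C → rt
Reagents that add atoms: none
Why: Chemoselective transesterification, because magnesium methoxide cleaves the unhindered primary allylic acetate much faster than the secondary C5 acetate.

Step 13
Reactants: 18 allylic alcohol
Product: 19 3,4-epoxy alcohol (3S,4S,5R,9S,14R)
Conditions: Ti(Oi-Pr)4 (20 mol%), L-(+)-DET (24 mol%), t-BuOOH, 4 Å MS, CH2Cl2, −25 °C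
Reagents that add atoms: tert-butyl hydroperoxide, CC(C)(C)OO
Why: Sharpless asymmetric epoxidation with L-(+)-tartrate gives 3S,4S as it does with geraniol, and the 14R secondary allylic alcohol is the slow-reacting enantiomer for this tartrate, so C1=C15 stays intact.

Step 14
Reactants: 19 epoxy alcohol
Product: 20 acyclic epoxy aldehyde (3R,4S,5R,9S,14R; 3R by CIP priority change only)
Conditions: TEMPO (10 mol%), PhI(OAc)2 (1.1 equiv), CH2Cl2, 0 °C; used directly
Reagents that add atoms: none
Why: Oxoammonium (TEMPO/PhI(OAc)2) oxidation is selective for the primary alcohol over the hindered secondary 14-OH and does not epimerise or open the epoxide.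

Step 15 (key step)
Reactants: 20 acyclic epoxy aldehyde
Product: 22 (1R,2S,3S,4S,5R,9S,14R,7E,11E)-5-acetoxy-3,4-epoxy-9,16-bis(tert-butyldimethylsilyloxy)cembra-7,11,15(17)-triene-2,14-diol, via chloro(methyl)aluminium 14-alkoxide 21 (not isolated)
Conditions: Me2AlCl (2.5 equiv), CH2Cl2, 1 mM (syringe-pump addition of 20), −78 → −30 °C; aq. Rochelle salt
Reagents that add atoms: none
Why: Proposed new method: the first equivalent of Me2AlCl converts the free 14-OH into an aluminium alkoxide that binds the C2 aldehyde, so ring closure becomes a templated type-I carbonyl-ene reaction through a six-membered C2/C1/C15/C17/H/O2 array fused to the O14–Al–O2 chelate; A1,3 strain with the Z-methyl C17 holds H14 in the alkene plane, so delivery syn to O14 sets 1R; O2 must lie gauche to both C14 and C15, so H is taken from C17 and not from C16H2OTBS, and C3 goes anti to C14, which sets 2S (trans C1/C2) and is also the Felkin–Anh face of the epoxy aldehyde (matched); the closest known reactions are alkylaluminium-chloride-promoted ene macrocyclisations of ω-isopropylidene aldehydes to 14-membered homoallylic alcohols and hydroxy-directed ene reactions of A1,3-strained allylic alcohols.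

Step 16
Reactants: 22 macrocyclic 2,14-diol
Product: 23 14-O-acetate of 22 (1S,2S,3S,4S,5R,9S,14R; 1S by CIP priority change only)
Conditions: Ac2O (1.1 equiv), Et3N, DMAP (5 mol%), CH2Cl2, −40 °C
Reagents that add atoms: acetic anhydride, CC(=O)OC(C)=O
Why: Site-selective acylation, since 14-OH has a CH2 neighbour whereas 2-OH lies between two branched carbons, is inductively deactivated and is hydrogen-bonded to the oxirane.

Step 17
Reactants: 23 bis-silyl ether
Product: 24 5,14-diacetoxy-3,4-epoxycembra-7,11,15(17)-triene-2,9,16-triol (1S,2S,3S,4S,5R,9S,14R)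
Conditions: HF·pyridine, pyridine, THF, 0 °C → rt
Reagents that add atoms: none
Why: Buffered fluoride desilylation removes both TBS groups at once; the acidic buffer avoids acetate migration and Payne rearrangement, and trisubstituted epoxides tolerate it.

Step 18
Reactants: 24 triol
Product: 27 michaolide A, via hydroxy enal 25 (not isolated), via lactol 26 (not isolated)
Conditions: TEMPO (20 mol%), PhI(OAc)2 (2.5 equiv), CH2Cl2, 0 °C → rt
Reagents that add atoms: none
Why: Oxidative lactonisation of a 2-methylene-1,4-diol, in which the primary allylic 16-OH is oxidised first, 2-OH closes the lactol (14-O is blocked as acetate) and the lactol is oxidised faster than the hindered secondary 9-OH; no stereocentre changes.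

## Compound list
1 | tiglic aldehyde, (E)-2-methylbut-2-enal | C/C=C(\C)C=O | starting material
2 | (1E)-1-(tert-butyldimethylsilyloxy)-2-methylbuta-1,3-diene | C=C/C(C)=C/O[Si](C)(C)C(C)(C)C | intermediate
3 | (E)-4-acetoxy-2-methylbut-2-enal | CC(=O)OC/C=C(\C)C=O | starting material
4 | (2E,5R,6E)-8-acetoxy-5-hydroxy-2,6-dimethylocta-2,6-dienal | CC(=O)OC/C=C(\C)[C@H](O)C/C=C(\C)C=O | intermediate
5 | (2E,5R,6E)-5,8-diacetoxy-2,6-dimethylocta-2,6-dienal | CC(=O)OC/C=C(\C)[C@H](OC(C)=O)C/C=C(\C)C=O | intermediate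
6 | C2–C13 hydroxy trienal (5R,9S) | CC(=O)OC/C=C(\C)[C@H](OC(C)=O)C/C=C(\C)[C@@H](O)C/C=C(\C)C=O | intermediate
7 | 9-O-TBS trienal | CC(=O)OC/C=C(\C)[C@H](OC(C)=O)C/C=C(\C)[C@@H](O[Si](C)(C)C(C)(C)C)C/C=C(\C)C=O | intermediate
8 | C2–C14 tetraene (terminal diene) | CC(=O)OC/C=C(\C)[C@H](OC(C)=O)C/C=C(\C)[C@@H](O[Si](C)(C)C(C)(C)C)C/C=C(\C)C=C | intermediate
9 | B-alkyl-9-BBN adduct (B on C14) | CC(=O)OC/C=C(\C)[C@H](OC(C)=O)C/C=C(\C)[C@@H](O[Si](C)(C)C(C)(C)C)C/C=C(\C)CCB1C2CCCC1CCC2 | intermediate
10 | C14 primary alcohol | CC(=O)OC/C=C(\C)[C@H](OC(C)=O)C/C=C(\C)[C@@H](O[Si](C)(C)C(C)(C)C)C/C=C(\C)CCO | intermediate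
11 | C14 aldehyde | CC(=O)OC/C=C(\C)[C@H](OC(C)=O)C/C=C(\C)[C@@H](O[Si](C)(C)C(C)(C)C)C/C=C(\C)CC=O | intermediate
12 | propargyl alcohol | C#CCO | starting material
13 | (E)-alkenylalane, O-aluminated | C[Al](C)/C=C(\C)CO[Al](C)C | intermediate
14 | (E)-3-iodo-2-methylprop-2-en-1-ol | OC/C(C)=C/I | intermediate
15 | TBS ether of 14 | CC(C)(C)[Si](C)(C)OC/C(C)=C/I | intermediate
16 | alkenylchromium(III) dichloride | CC(C)(C)[Si](C)(C)OC/C(C)=C/[Cr](Cl)Cl | intermediate
17 | open C20 chain, 2,5-di-OAc, 9,16-di-OTBS, 14-OH (5R,9S,14R) | CC(=O)OC/C=C(\C)[C@H](OC(C)=O)C/C=C(\C)[C@@H](O[Si](C)(C)C(C)(C)C)C/C=C(\C)C[C@@H](O)/C=C(\C)CO[Si](C)(C)C(C)(C)C | intermediate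
18 | 2,14-diol (C2 allylic alcohol) | OC/C=C(\C)[C@H](OC(C)=O)C/C=C(\C)[C@@H](O[Si](C)(C)C(C)(C)C)C/C=C(\C)C[C@@H](O)/C=C(\C)CO[Si](C)(C)C(C)(C)C | intermediate
19 | 3,4-epoxy alcohol (3S,4S,5R,9S,14R) | OC[C@@H]1O[C@@]1(C)[C@H](OC(C)=O)C/C=C(\C)[C@@H](O[Si](C)(C)C(C)(C)C)C/C=C(\C)C[C@@H](O)/C=C(\C)CO[Si](C)(C)C(C)(C)C | intermediate
20 | acyclic epoxy aldehyde | O=C[C@@H]1O[C@@]1(C)[C@H](OC(C)=O)C/C=C(\C)[C@@H](O[Si](C)(C)C(C)(C)C)C/C=C(\C)C[C@@H](O)/C=C(\C)CO[Si](C)(C)C(C)(C)C | intermediate
21 | chloro(methyl)aluminium 14-alkoxide of 20 | O=C[C@@H]1O[C@@]1(C)[C@H](OC(C)=O)C/C=C(\C)[C@@H](O[Si](C)(C)C(C)(C)C)C/C=C(\C)C[C@@H](O[Al](C)Cl)/C=C(\C)CO[Si](C)(C)C(C)(C)C | intermediate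
22 | macrocyclic 2,14-diol | C=C(CO[Si](C)(C)C(C)(C)C)[C@@H]1[C@H](O)C/C(C)=C/C[C@H](O[Si](C)(C)C(C)(C)C)/C(C)=C/C[C@@H](OC(C)=O)[C@]2(C)O[C@H]2[C@H]1O | intermediate
23 | 14-O-acetate | C=C(CO[Si](C)(C)C(C)(C)C)[C@@H]1[C@H](OC(C)=O)C/C(C)=C/C[C@H](O[Si](C)(C)C(C)(C)C)/C(C)=C/C[C@@H](OC(C)=O)[C@]2(C)O[C@H]2[C@H]1O | intermediate
24 | 2,9,16-triol | C=C(CO)[C@@H]1[C@H](OC(C)=O)C/C(C)=C/C[C@H](O)/C(C)=C/C[C@@H](OC(C)=O)[C@]2(C)O[C@H]2[C@H]1O | intermediate
25 | 2,9-dihydroxy-16-al | C=C(C=O)[C@@H]1[C@H](OC(C)=O)C/C(C)=C/C[C@H](O)/C(C)=C/C[C@@H](OC(C)=O)[C@]2(C)O[C@H]2[C@H]1O | intermediate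
26 | 2,16-lactol (C16 epimers) | C=C1C(O)O[C@H]2[C@H]1[C@H](OC(C)=O)C/C(C)=C/C[C@H](O)/C(C)=C/C[C@@H](OC(C)=O)[C@]1(C)O[C@@H]21 | intermediate
27 | michaolide A | C=C1C(=O)O[C@H]2[C@H]1[C@H](OC(C)=O)C/C(C)=C/C[C@H](O)/C(C)=C/C[C@@H](OC(C)=O)[C@]1(C)O[C@@H]21 | target

## Step count
- Total: 18 steps.
- Longest linear sequence: 16 steps (steps 1–8 and 11–18). Steps 9–10 form a two-step side branch.

## Steps most likely to fail

**Step 15, ene macrocyclisation.**
- Risks: the alkene is deactivated by two allylic oxygens. The epoxy aldehyde may be opened by chloride. It may also be reduced by a Meerwein–Ponndorf-type hydride shift from C14 within the chelate.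
- Fallback: postpone the oxirane, setting out from 18 and returning at 22. TEMPO/PhI(OAc)2 oxidises 18 to the acyclic tetraenal F1.
- The same aluminium-templated ene closure is run on this sturdier enal. It gives the macrocyclic allylic alcohol F2.
- Sharpless epoxidation of F2 with L-(+)-DET then gives 22. F2 carries the fast-reacting carbinol configuration, whose erythro product is the one required.

**Step 16, site-selective acetylation of the 2,14-diol.**
- Risk: 2-OH may compete with 14-OH for the acylating agent.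
- Fallback: differentiate the two hydroxyls by ring formation instead of acylation, setting out from 22 and returning at 27. Brief buffered HF·pyridine removes only the primary allylic silyl group and gives the 9-O-TBS triol F3.
- MnO2 oxidises the single allylic alcohol of F3. O2 is gauche to C15 in the extended C13–C3 segment and O14 is anti, so closure onto O2 is expected. It gives the 14-hydroxy lactone F4.
- The only free hydroxyl of F4 is then acetylated without ambiguity to 9-O-TBS-michaolide A F5. HF·pyridine releases 27.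

**Step 11, asymmetric Ni/Cr coupling on a fragile aldehyde.**
- Risk: ligand control at C14 may be modest.
- Fallback: set C14 by ketone reduction, setting out from 11 and 15 and returning at 17. A ligand-free Ni/Cr coupling gives the C14-epimeric alcohol mixture F6.
- Dess–Martin oxidation of F6 gives the C14 dienone F7.
- Corey–Bakshi–Shibata reduction with (S)-Me-CBS and BH3·SMe2 treats the alkenyl group as the large substituent. It gives 17 with 14R.

## Further compounds
F1 | step 15 | acyclic tetraenal (2-oxo analogue of 18; 5R,9S,14R) | O=C/C=C(\C)[C@H](OC(C)=O)C/C=C(\C)[C@@H](O[Si](C)(C)C(C)(C)C)C/C=C(\C)C[C@@H](O)/C=C(\C)CO[Si](C)(C)C(C)(C)C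
F2 | step 15 | (1R,2R,5R,9S,14R,3E,7E,11E)-5-acetoxy-9,16-bis(tert-butyldimethylsilyloxy)cembra-3,7,11,15(17)-tetraene-2,14-diol | C=C(CO[Si](C)(C)C(C)(C)C)[C@@H]1[C@H](O)C/C(C)=C/C[C@H](O[Si](C)(C)C(C)(C)C)/C(C)=C/C[C@@H](OC(C)=O)/C(C)=C/[C@H]1O
F3 | step 16 | 9-O-TBS 2,14,16-triol | C=C(CO)[C@@H]1[C@H](O)C/C(C)=C/C[C@H](O[Si](C)(C)C(C)(C)C)/C(C)=C/C[C@@H](OC(C)=O)[C@]2(C)O[C@H]2[C@H]1O
F4 | step 16 | 14-hydroxy-9-O-TBS 16,2-lactone | C=C1C(=O)O[C@H]2[C@H]1[C@H](O)C/C(C)=C/C[C@H](O[Si](C)(C)C(C)(C)C)/C(C)=C/C[C@@H](OC(C)=O)[C@]1(C)O[C@@H]21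
F5 | step 16 | 9-O-TBS-michaolide A | C=C1C(=O)O[C@H]2[C@H]1[C@H](OC(C)=O)C/C(C)=C/C[C@H](O[Si](C)(C)C(C)(C)C)/C(C)=C/C[C@@H](OC(C)=O)[C@]1(C)O[C@@H]21
F6 | step 11 | C14-epimeric mixture of 17 | CC(=O)OC/C=C(\C)[C@H](OC(C)=O)C/C=C(\C)[C@@H](O[Si](C)(C)C(C)(C)C)C/C=C(\C)CC(O)/C=C(\C)CO[Si](C)(C)C(C)(C)C
F7 | step 11 | C14 dienone | CC(=O)OC/C=C(\C)[C@H](OC(C)=O)C/C=C(\C)[C@@H](O[Si](C)(C)C(C)(C)C)C/C=C(\C)CC(=O)/C=C(\C)CO[Si](C)(C)C(C)(C)C
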